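**Retrosynthetic overview**

1. Target (Z-dienone) ⇐ stereospecific syn-dehydration of a syn β-hydroxy ketone ⇐ aldol addition of the α′-enolate of the bromo-hydroxy-enone to (E)-pent-2-enal.
2. α-Bromoenone ⇐ bromination–dehydrobromination of (R)-4-alkyl-4-hydroxycyclopent-2-enone.
3. Hydroxy-enone ⇐ 1-alkylcyclopentadiene + O2: the [4+2] addition makes both C–O bonds, the tertiary carbinol C–O included; an enantiomer-selective Kornblum–DeLaMare opening of the racemic peroxide fixes the absolute configuration.
4. 1-Alkylcyclopentadiene ⇐ sodium cyclopentadienide + methyl 8-bromooctanoate.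
5. Rings: the five-membered carbocycle is bought; the only ring formed is the transient 2,3-dioxabicyclo[2.2.1]heptene (step 2), opened again in the same flask.

Assumption: the sense of enantiomer selection of the cinchona base in step 2 cannot be predicted; the route is written for the pseudoenantiomer (cupreidine or cupreine series, fixed by one screening run) that consumes the (1R,4S)-peroxide, and that step cannot exceed 50% yield.

**Step 1**
Reactants: 1 sodium cyclopentadienide; 2 methyl 8-bromooctanoate
Product: 4 methyl 8-(cyclopenta-1,3-dien-1-yl)octanoate, via cyclopenta-2,4-dien-1-yl isomer 3 (not isolated)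
Conditions: sodium cyclopentadienide (1.3 equiv, 2 M in THF), THF, −30 → 0 °C, 2 h; aq. NH4Cl, pentane extraction; then 23 °C, 4 h; solution used at once (4 : 2-alkyl isomer about 8 : 1)
Reagents that add atoms: none
Why: SN2 alkylation of the cyclopentadienide at the primary bromide (faster than attack at the ester at or below 0 °C) gives the 5-alkyl diene 3, whose thermal suprafacial [1,5]-hydrogen shift to the 1-alkyl diene 4 is roughly ten times faster than the next shift to the 2-alkyl isomer; no stereocentre is formed.

**Step 2**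
Reactants: 4 methyl 8-(cyclopenta-1,3-dien-1-yl)octanoate
Product: 6 methyl 8-[(1R)-1-hydroxy-4-oxocyclopent-2-en-1-yl]octanoate, via racemic endoperoxide 5 (not isolated)
Conditions: O2, meso-tetraphenylporphyrin (0.2 mol %), visible light, CH2Cl2, −78 °C; then 9-O-acetylcupreidine or 9-O-acetylcupreine (10 mol %, the pseudoenantiomer that gives (R)-6), dark, −50 °C, stopped at about 50% conversion; cold silica chromatography
Reagents that add atoms: dioxygen, O=O
Why: Proposed new method: singlet oxygen adds suprafacially across C1/C4 of the s-cis diene ([4+2] photooxygenation, forming both C–O bonds including the tertiary one), and the racemic bicyclic peroxide is then resolved by an enantiomer-selective Kornblum–DeLaMare rearrangement in which the quinuclidine nitrogen of the bifunctional cinchona base removes the only bridgehead hydrogen (C4–H) while its 6′-OH hydrogen-bonds the peroxide oxygen that becomes the tertiary alkoxide, a two-point fit open to one enantiomer only, so the (1R,4S)-peroxide collapses to (R)-6 with its C1–O bond untouched and the (1S,4R)-peroxide is left behind; the closest known reaction type is the cinchona-base-catalysed desymmetrising Kornblum–DeLaMare rearrangement of meso endoperoxides with two equivalent C–H bonds, not yet shown as a kinetic resolution of a bridgehead-alkylated 2,3-dioxabicyclo[2.2.1]heptene.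

**Step 3**
Reactants: 6 methyl 8-[(1R)-1-hydroxy-4-oxocyclopent-2-en-1-yl]octanoate
Product: 8 methyl 8-[(1R)-3-bromo-1-hydroxy-4-oxocyclopent-2-en-1-yl]octanoate, via trans-2,3-dibromide 7 (not isolated)
Conditions: Br2 (1.05 equiv), CH2Cl2, −20 °C; then Et3N (1.6 equiv), −20 → 0 °C
Reagents that add atoms: bromine, BrBr
Why: Bromine adds anti across the enone C=C and triethylamine removes the acidic α-hydrogen with loss of the β-bromide (bromination–dehydrobromination by E1cB), the standard way to an α-bromoenone; the tertiary carbinol centre is not involved.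

**Step 4**
Reactants: 8 methyl 8-[(1R)-3-bromo-1-hydroxy-4-oxocyclopent-2-en-1-yl]octanoate; 9 (E)-pent-2-enal
Product: 12 methyl 8-[(1R,5S)-3-bromo-1-hydroxy-5-[(1S,2E)-1-hydroxypent-2-en-1-yl]-4-oxocyclopent-2-en-1-yl]octanoate, via dilithium dianion 10 (not isolated), via bis-titanium dienolate 11 (not isolated)
Conditions: 8 added to lithium diisopropylamide (2.15 equiv), THF, −78 °C; ClTi(OiPr)3 (2.3 equiv), −78 → −45 °C; 9 (1.3 equiv), −78 °C, 1 h; aq. NH4Cl
Reagents that add atoms: none
Why: Inverse addition to the amide base forms the alkoxide–dienolate at C5, the only enolisable ring position, and after transmetalation the tris(isopropoxy)titanium enolate adds 1,2 to the enal (titanium-mediated aldol addition), which is erythro (syn)-selective for cyclic ketone enolates whatever their geometry, so C5 and C1′ are set syn; attack anti to the alkyl chain at C1 is expected, but the C5 epimer of the same syn pair converges in step 5.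

**Step 5**
Reactants: 12 methyl 8-[(1R,5S)-3-bromo-1-hydroxy-5-[(1S,2E)-1-hydroxypent-2-en-1-yl]-4-oxocyclopent-2-en-1-yl]octanoate
Product: 14 methyl 8-[(1S,5Z)-3-bromo-1-hydroxy-4-oxo-5-[(2E)-pent-2-en-1-ylidene]cyclopent-2-en-1-yl]octanoate, via O-allyl isourea 13 (not isolated)
Conditions: N,N′-dicyclohexylcarbodiimide (2 equiv), CuCl (0.2 equiv), Et2O, 23 °C, dark, 12 h
Reagents that add atoms: none
Why: Copper-catalysed addition of the secondary allylic alcohol to the carbodiimide gives isourea 13, whose imino nitrogen removes the acidic C5–H through a six-membered cyclic transition state (stereospecific syn-elimination, carbodiimide/CuCl dehydration of aldols), so the syn aldol gives the exocyclic alkene with the butenyl group cis to the ketone, i.e. (5Z); the tertiary alcohol is inert, and C1 changes descriptor from R to S only because C5 becomes sp2.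

**Compound list**

1 | sodium cyclopentadienide | [Na+].[CH-]1C=CC=C1 | starting material
2 | methyl 8-bromooctanoate | COC(=O)CCCCCCCBr | starting material
3 | methyl 8-(cyclopenta-2,4-dien-1-yl)octanoate | COC(=O)CCCCCCCC1C=CC=C1 | intermediate
4 | methyl 8-(cyclopenta-1,3-dien-1-yl)octanoate | COC(=O)CCCCCCCC1=CC=CC1 | intermediate
5 | racemic methyl 8-(2,3-dioxabicyclo[2.2.1]hept-5-en-1-yl)octanoate (peroxide bridge necessarily cis; both enantiomers present) | COC(=O)CCCCCCCC12CC(C=C1)OO2 | intermediate
6 | methyl 8-[(1R)-1-hydroxy-4-oxocyclopent-2-en-1-yl]octanoate | C1C(=O)C=C[C@@]1(O)CCCCCCCC(=O)OC | intermediate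
7 | methyl 8-[(1R,2S,3S)-2,3-dibromo-1-hydroxy-4-oxocyclopentyl]octanoate (trans-dibromide, drawn as the expected major diastereomer) | C1C(=O)[C@H](Br)[C@@H](Br)[C@@]1(O)CCCCCCCC(=O)OC | intermediate
8 | methyl 8-[(1R)-3-bromo-1-hydroxy-4-oxocyclopent-2-en-1-yl]octanoate | C1C(=O)C(Br)=C[C@@]1(O)CCCCCCCC(=O)OC | intermediate
9 | (E)-pent-2-enal | CC/C=C/C=O | starting material
10 | dilithium salt of methyl 8-[(1R)-3-bromo-1,4-dioxidocyclopenta-2,4-dien-1-yl]octanoate | [Li+].[Li+].C1=C([O-])C(Br)=C[C@@]1([O-])CCCCCCCC(=O)OC | intermediate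
11 | methyl 8-[(1R)-3-bromo-1,4-bis{[tri(propan-2-yloxy)titanio]oxy}cyclopenta-2,4-dien-1-yl]octanoate | C1=C(O[Ti](OC(C)C)(OC(C)C)OC(C)C)C(Br)=C[C@@]1(O[Ti](OC(C)C)(OC(C)C)OC(C)C)CCCCCCCC(=O)OC | intermediate
12 | methyl 8-[(1R,5S)-3-bromo-1-hydroxy-5-[(1S,2E)-1-hydroxypent-2-en-1-yl]-4-oxocyclopent-2-en-1-yl]octanoate (syn aldol) | CC/C=C/[C@H](O)[C@@H]1C(=O)C(Br)=C[C@@]1(O)CCCCCCCC(=O)OC | intermediate
13 | methyl 8-[(1R,5S)-3-bromo-5-[(1S,2E)-1-[(N,N′-dicyclohexylcarbamimidoyl)oxy]pent-2-en-1-yl]-1-hydroxy-4-oxocyclopent-2-en-1-yl]octanoate | CC/C=C/[C@H](OC(=NC1CCCCC1)NC1CCCCC1)[C@@H]2C(=O)C(Br)=C[C@@]2(O)CCCCCCCC(=O)OC | intermediate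
14 | methyl 8-[(1S,5Z)-3-bromo-1-hydroxy-4-oxo-5-[(2E)-pent-2-en-1-ylidene]cyclopent-2-en-1-yl]octanoate | CC/C=C/C=C1\C(=O)C(Br)=C[C@@]1(O)CCCCCCCC(=O)OC | target

**Step count and risks**

Total step count: 5. Longest linear sequence: 5 steps (from 1 and 2).

The three steps most likely to fail:

Step 2 (the proposed new step). The selectivity factor of the resolution may be too low at the temperature the labile [2.2.1] peroxide tolerates, and the yield is capped at 50%. Fallback with known chemistry, setting out from 4: photooxygenation exactly as in step 2, then triethylamine at −78 → 0 °C (ordinary achiral Kornblum–DeLaMare rearrangement of 5) gives racemic methyl 8-(1-hydroxy-4-oxocyclopent-2-en-1-yl)octanoate F1. Its enantiomers are separated by preparative supercritical-fluid chromatography on an amylose-type chiral stationary phase; the (R)-enantiomer is 6, where the route is rejoined.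

Step 4. The syn selectivity of the titanium enolate may be eroded by the neighbouring titanated alkoxide. The mono-alkoxide of 8 can open by retro-aldol (racemisation) if dianion formation is slow, and the ester may enolise. Fallback setting out from 8: trimethylsilyl triflate and triethylamine (CH2Cl2, −78 °C) give methyl 8-[(1R)-3-bromo-1,4-bis(trimethylsilyloxy)cyclopenta-2,4-dien-1-yl]octanoate F2. F2 is added to 9 under fluoride catalysis (tetrabutylammonium difluorotriphenylsilicate, THF, −78 °C; Mukaiyama aldol through an open, erythro-selective transition state) to give methyl 8-[(1R,5S)-3-bromo-4-oxo-1-(trimethylsilyloxy)-5-[(1S,2E)-1-(trimethylsilyloxy)pent-2-en-1-yl]cyclopent-2-en-1-yl]octanoate F3. Dilute aqueous HCl in THF at 0 °C removes both silyl groups and returns to the route at 12.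

Step 5. The isourea may eliminate by E1cB (loss of stereospecificity) or rearrange allylically. The (5Z)-dienone is probably the less stable isomer and could drift to (5E); any anti aldol carried over from step 4 also ends as the (5E) isomer, which must be removed by chromatography. Fallback setting out from 12: methanesulfonyl chloride and triethylamine give methyl 8-[(1R,5S)-3-bromo-1-hydroxy-5-[(1S,2E)-1-(methanesulfonyloxy)pent-2-en-1-yl]-4-oxocyclopent-2-en-1-yl]octanoate F4. DBU then eliminates it by E1cB, mainly to methyl 8-[(1S,5E)-3-bromo-1-hydroxy-4-oxo-5-[(2E)-pent-2-en-1-ylidene]cyclopent-2-en-1-yl]octanoate F5. Thioxanthone-sensitised irradiation (405 nm, benzene) takes F5 to a photostationary E/Z mixture, from which 14 is separated by chromatography and F5 is recycled; the route is rejoined at 14.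

**Further compounds**

F1 | step 2 | racemic methyl 8-(1-hydroxy-4-oxocyclopent-2-en-1-yl)octanoate | COC(=O)CCCCCCCC1(O)CC(=O)C=C1
F2 | step 4 | methyl 8-[(1R)-3-bromo-1,4-bis(trimethylsilyloxy)cyclopenta-2,4-dien-1-yl]octanoate | C1=C(O[Si](C)(C)C)C(Br)=C[C@@]1(O[Si](C)(C)C)CCCCCCCC(=O)OC
F3 | step 4 | methyl 8-[(1R,5S)-3-bromo-4-oxo-1-(trimethylsilyloxy)-5-[(1S,2E)-1-(trimethylsilyloxy)pent-2-en-1-yl]cyclopent-2-en-1-yl]octanoate | CC/C=C/[C@H](O[Si](C)(C)C)[C@@H]1C(=O)C(Br)=C[C@@]1(O[Si](C)(C)C)CCCCCCCC(=O)OC
F4 | step 5 | methyl 8-[(1R,5S)-3-bromo-1-hydroxy-5-[(1S,2E)-1-(methanesulfonyloxy)pent-2-en-1-yl]-4-oxocyclopent-2-en-1-yl]octanoate | CC/C=C/[C@H](OS(C)(=O)=O)[C@@H]1C(=O)C(Br)=C[C@@]1(O)CCCCCCCC(=O)OC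
F5 | step 5 | methyl 8-[(1S,5E)-3-bromo-1-hydroxy-4-oxo-5-[(2E)-pent-2-en-1-ylidene]cyclopent-2-en-1-yl]octanoate | CC/C=C/C=C1/C(=O)C(Br)=C[C@@]1(O)CCCCCCCC(=O)OC
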